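**Retrosynthetic overview**
1. Target 24 ⇐ macrocyclic ketol 21 + (R)-2-methylbutanoic acid 23 (C8–O ester, last step; 23 from tiglic acid by asymmetric hydrogenation).
2. 21 ⇐ seco keto-aldehyde 19: C7–C8 bond by a chiral-phosphoric-acid-catalysed intramolecular allylboration, which closes the ten-membered carbocycle last and creates C7, C8 and the exocyclic methylene.
3. 19 ⇐ butenolide allylboronate 15 (C8 added to the C9 acid with CH2N2); the butenolide (lactone ring, formed first) ⇐ γ-hydroxy alkynoate 10 by hydroalumination/borylmethylation with ICH2Bpin.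
4. C4/C5 ⇐ hydroxyl-directed epoxidation and invertive epoxide hydrolysis; C6 ⇐ catalytic asymmetric propiolate addition to enal 7.
5. 7 ⇐ geranyl acetate 1: SeO2/NaClO2 oxidation of the (E)-methyl to the C9 acid, then Ru-catalysed asymmetric hydrogenation (C10, first stereocentre).

Locants used throughout: ring C1–C10; C4 (Me C15, OH), C5 (O-isobutyryl), C6 (lactone O), C7 (bears C11(=C13H2)–C12 lactone carbonyl), C8 (O-acyl), C9 (C=O), C10 (Me C14). Bpin = 4,4,5,5-tetramethyl-1,3,2-dioxaborolan-2-yl.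
Assumption: the sense of induction of each chiral catalyst is assigned by analogy with its established facial preference (none has been run on these substrates); if a sense proves opposite, the mirror-image catalyst is used.

**Step 1**
Reactants: 1 geranyl acetate [(2E)-3,7-dimethylocta-2,6-dien-1-yl acetate]
Product: 2 (2E,6E)-3,7-dimethyl-8-oxoocta-2,6-dien-1-yl acetate
Conditions: SeO2 (1.1 equiv), EtOH, reflux
Reagents that add atoms: selenium dioxide, O=[Se]=O
Why: Riley allylic oxidation (ene reaction then [2,3]-sigmatropic shift) takes the (E)-methyl of the electron-rich terminal alkene to the (E)-enal, the 2,3-alkene being deactivated by the allylic acetate; no stereocentre is formed.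

**Step 2**
Reactants: 2 (2E,6E)-3,7-dimethyl-8-oxoocta-2,6-dien-1-yl acetate
Product: 3 (2E,6E)-8-acetoxy-2,6-dimethylocta-2,6-dienoic acid
Conditions: NaClO2, NaH2PO4, 2-methyl-2-butene, tBuOH/H2O, 20 °C
Reagents that add atoms: sodium chlorite (NaClO2), [Na+].[O-]Cl=O
Why: Pinnick oxidation converts the enal into the acid without touching either alkene geometry, the hypochlorous acid being trapped by 2-methyl-2-butene.

**Step 3**
Reactants: 3 (2E,6E)-8-acetoxy-2,6-dimethylocta-2,6-dienoic acid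
Product: 4 (2R,6E)-8-acetoxy-2,6-dimethyloct-6-enoic acid
Conditions: H2 (4 atm), Ru(OAc)2[(R)-H8-BINAP] (0.5 mol%), MeOH, 20 °C
Reagents that add atoms: none
Why: Carboxylate-directed asymmetric hydrogenation of the (E)-2-methyl-2-enoic acid on the Ru–diphosphine dicarboxylate sets C10 as R (first stereocentre; same catalyst and facial sense as for tiglic acid in step 15), while the non-coordinating trisubstituted allylic acetate alkene is left alone.

**Step 4**
Reactants: 4 (2R,6E)-8-acetoxy-2,6-dimethyloct-6-enoic acid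
Product: 5 tert-butyl (2R,6E)-8-acetoxy-2,6-dimethyloct-6-enoate
Conditions: Boc2O, DMAP (cat.), tBuOH, 30 °C
Reagents that add atoms: di-tert-butyl dicarbonate, CC(C)(C)OC(=O)OC(=O)OC(C)(C)C
Why: DMAP-catalysed tert-butyl esterification through the mixed carbonic anhydride masks C9 for the organozinc and hydride steps ahead without enolising C10.

**Step 5**
Reactants: 5 tert-butyl (2R,6E)-8-acetoxy-2,6-dimethyloct-6-enoate
Product: 6 tert-butyl (2R,6E)-8-hydroxy-2,6-dimethyloct-6-enoate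
Conditions: K2CO3 (cat.), MeOH, 0 → 20 °C
Reagents that add atoms: none
Why: Base-catalysed transesterification (methanolysis) frees the allylic alcohol; the hindered tert-butyl ester and C10 are untouched.

**Step 6**
Reactants: 6 tert-butyl (2R,6E)-8-hydroxy-2,6-dimethyloct-6-enoate
Product: 7 tert-butyl (2R,6E)-2,6-dimethyl-8-oxooct-6-enoate
Conditions: MnO2 (activated, excess), CH2Cl2, 20 °C
Reagents that add atoms: none
Why: MnO2 oxidises only the allylic alcohol and gives the (E)-enal without double-bond isomerisation.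

**Step 7**
Reactants: 7 tert-butyl (2R,6E)-2,6-dimethyl-8-oxooct-6-enoate; 8 methyl propiolate
Product: 9 11-tert-butyl 1-methyl (4R,5E,10R)-4-hydroxy-6,10-dimethylundec-5-en-2-ynedioate
Conditions: Me2Zn (3 equiv), (S,S)-ProPhenol (10 mol%), Ph3PO (20 mol%), toluene, 4 °C; NH4Cl (aq.)
Reagents that add atoms: none
Why: Zn/ProPhenol-catalysed asymmetric alkynylation: the dinuclear zinc alkoxide delivers the zinc propiolate to the Si face of the enal in a 1,2-addition and sets C6 under catalyst control (4R in 9), the remote C10 centre exerting no influence.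

**Step 8**
Reactants: 9 11-tert-butyl 1-methyl (4R,5E,10R)-4-hydroxy-6,10-dimethylundec-5-en-2-ynedioate
Product: 10 tert-butyl (2R)-5-[(2R,3R)-3-[(1S)-1-hydroxy-4-methoxy-4-oxobut-2-yn-1-yl]-2-methyloxiran-2-yl]-2-methylpentanoate
Conditions: mCPBA (1.2 equiv), NaHCO3, CH2Cl2, 0 °C
Reagents that add atoms: 3-chloroperoxybenzoic acid, O=C(OO)c1cccc(Cl)c1
Why: Hydroxyl-directed (Henbest) peracid epoxidation: A(1,3) strain with the cis methyl C15 holds the C6–H bond in the alkene plane, so the hydrogen-bonded peracid attacks the face syn to OH and gives the threo epoxy alcohol (C4 R, C5 R), while the electron-poor alkynoate is inert.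

**Step 9**
Reactants: 10 tert-butyl (2R)-5-[(2R,3R)-3-[(1S)-1-hydroxy-4-methoxy-4-oxobut-2-yn-1-yl]-2-methyloxiran-2-yl]-2-methylpentanoate; 11 2-(iodomethyl)-4,4,5,5-tetramethyl-1,3,2-dioxaborolane (ICH2Bpin)
Product: 13 tert-butyl (2R)-2-methyl-5-[(2R,3R)-2-methyl-3-[(2S)-5-oxo-4-(pinacolborylmethyl)-2,5-dihydrofuran-2-yl]oxiran-2-yl]pentanoate, via bis(diisobutylaluminium) alkoxide/α-aluminio enoate 12 (not isolated)
Conditions: iBu2AlH (2.3 equiv), HMPA, THF, −40 °C; then 11, −40 → 20 °C; KNaC4H4O6 (aq.)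
Reagents that add atoms: none
Why: Conjugate syn-hydroalumination of the 2-alkynoate by the HMPA-complexed hydride, then C-alkylation of the α-aluminio acrylate with the α-iodo boronate (boron ate complex, 1,2-shift), places CH2Bpin cis to H7 so that the C6 alkoxide sits cis to the ester and lactonises to the butenolide (the established entry to 2-alkoxycarbonyl allylboronates); the trisubstituted epoxide survives at low temperature.

**Step 10**
Reactants: 13 tert-butyl (2R)-2-methyl-5-[(2R,3R)-2-methyl-3-[(2S)-5-oxo-4-(pinacolborylmethyl)-2,5-dihydrofuran-2-yl]oxiran-2-yl]pentanoate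
Product: 14 tert-butyl (2R,6S,7R)-6,7-dihydroxy-2,6-dimethyl-7-[(2S)-5-oxo-4-(pinacolborylmethyl)-2,5-dihydrofuran-2-yl]heptanoate
Conditions: HClO4 (5 mol%), THF/H2O (3:1), 0 → 20 °C
Reagents that add atoms: water, O
Why: Acid-catalysed epoxide hydrolysis: water opens the protonated epoxide at the tertiary carbon C4 with inversion (giving 4S) while the C5–O bond is retained, which delivers the erythro C4/C5 diol.

**Step 11**
Reactants: 14 tert-butyl (2R,6S,7R)-6,7-dihydroxy-2,6-dimethyl-7-[(2S)-5-oxo-4-(pinacolborylmethyl)-2,5-dihydrofuran-2-yl]heptanoate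
Product: 15 tert-butyl (2R,6S,7R)-6-hydroxy-2,6-dimethyl-7-(2-methylpropanoyloxy)-7-[(2S)-5-oxo-4-(pinacolborylmethyl)-2,5-dihydrofuran-2-yl]heptanoate
Conditions: isobutyryl chloride (1.2 equiv), pyridine, CH2Cl2, 0 °C
Reagents that add atoms: isobutyryl chloride, CC(C)C(Cl)=O
Why: Chemoselective acylation of the secondary C5 hydroxyl (the tertiary C4–OH does not react), with pyridine as a base too weak to trigger vinylogous β-elimination of the new ester from the butenolide.

**Step 12**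
Reactants: 15 tert-butyl (2R,6S,7R)-6-hydroxy-2,6-dimethyl-7-(2-methylpropanoyloxy)-7-[(2S)-5-oxo-4-(pinacolborylmethyl)-2,5-dihydrofuran-2-yl]heptanoate
Product: 16 (2R,6S,7R)-6-hydroxy-2,6-dimethyl-7-(2-methylpropanoyloxy)-7-[(2S)-5-oxo-4-(pinacolborylmethyl)-2,5-dihydrofuran-2-yl]heptanoic acid
Conditions: CF3CO2H/CH2Cl2 (1:4), 0 °C
Reagents that add atoms: none
Why: Acidolysis (E1 loss of isobutene) of the tert-butyl ester; the secondary isobutyrate and the lactone are stable, and the ester-deactivated allylboronate is not protodeboronated by brief cold CF3CO2H.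

**Step 13**
Reactants: 16 (2R,6S,7R)-6-hydroxy-2,6-dimethyl-7-(2-methylpropanoyloxy)-7-[(2S)-5-oxo-4-(pinacolborylmethyl)-2,5-dihydrofuran-2-yl]heptanoic acid
Product: 18 (1R,2S,6R)-8-diazo-2-hydroxy-2,6-dimethyl-7-oxo-1-[(2S)-5-oxo-4-(pinacolborylmethyl)-2,5-dihydrofuran-2-yl]octyl 2-methylpropanoate, via mixed isobutyl carbonic anhydride 17 (not isolated)
Conditions: iBuOCOCl, N-methylmorpholine, THF, −15 °C; then CH2N2 (excess, Et2O), −15 → 0 °C
Reagents that add atoms: diazomethane, C=[N+]=[N-]; isobutyl chloroformate, CC(C)COC(Cl)=O (its atoms stay in 17 only)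
Why: Acylation of diazomethane by the mixed carbonic anhydride (first stage of an Arndt–Eistert sequence) adds C8 as the diazoketone without touching C10, at a temperature where cycloaddition to the trisubstituted butenolide is slow.

**Step 14**
Reactants: 18 (1R,2S,6R)-8-diazo-2-hydroxy-2,6-dimethyl-7-oxo-1-[(2S)-5-oxo-4-(pinacolborylmethyl)-2,5-dihydrofuran-2-yl]octyl 2-methylpropanoate
Product: 21 (3aR,4R,6R,10S,11R,11aS)-4,10-dihydroxy-6,10-dimethyl-3-methylidene-2,5-dioxododecahydrocyclodeca[b]furan-11-yl 2-methylpropanoate, via keto-aldehyde 19 (not isolated), via macrocyclic O-boryl adduct 20 (not isolated)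
Conditions: dimethyldioxirane (1.05 equiv, acetone), −20 °C, 15 min; then slow addition to (R)-TRIP (10 mol%), 4 Å MS, toluene (final 1 mM), 25 °C; NaHCO3 (aq.)
Reagents that add atoms: dimethyldioxirane, CC1(C)OO1
Why: Proposed new method: the dioxirane turns the diazoketone into a 1,2-keto-aldehyde (known), whose aldehyde is then attacked by the butenolide-embedded pinacol allylboronate under chiral phosphoric acid activation (P–OH to a boronate oxygen, P=O to the formyl C–H) in a chair transition state that closes the ten-membered ring; C7 adds anti to the C5 side chain (trans-fused lactone), the ring-locked geometry (C6 trans to CH2B) gives the anti, E-crotyl-type relationship and hence C8 R by Re-face attack, which (R)-TRIP also favours (matched), and the alkene transposes to the exocyclic methylene; the closest known reactions are the intermolecular chiral-phosphoric-acid-catalysed allylboration of aldehydes with allyl-Bpin and the Brønsted-acid-catalysed additions of 2-alkoxycarbonyl allylboronates that give α-methylene-γ-lactones, neither of which has been run as a macrocyclisation, on a butenolide allylboronate or on a keto-aldehyde made in the flask.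

**Step 15**
Reactants: 22 tiglic acid [(2E)-2-methylbut-2-enoic acid]
Product: 23 (2R)-2-methylbutanoic acid
Conditions: H2 (4 atm), Ru(OAc)2[(R)-H8-BINAP] (0.5 mol%), MeOH, 20 °C
Reagents that add atoms: none
Why: The same carboxylate-directed Ru-catalysed asymmetric hydrogenation as in step 3 gives the (R)-acid from achiral tiglic acid.

**Step 16**
Reactants: 21 (3aR,4R,6R,10S,11R,11aS)-4,10-dihydroxy-6,10-dimethyl-3-methylidene-2,5-dioxododecahydrocyclodeca[b]furan-11-yl 2-methylpropanoate; 23 (2R)-2-methylbutanoic acid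
Product: 24 (3aS,4R,6R,10S,11R,11aS)-10-hydroxy-6,10-dimethyl-3-methylidene-11-(2-methylpropanoyloxy)-2,5-dioxododecahydrocyclodeca[b]furan-4-yl (2R)-2-methylbutanoate (CNP0071420.1)
Conditions: DCC, DMAP (10 mol%), CH2Cl2, 0 → 20 °C
Reagents that add atoms: none
Why: Steglich esterification of the secondary α-ketol C8–OH (the tertiary C4–OH is inert) under mild conditions that keep C8, C10 and the acid α-centre from epimerising; it completes the target.

**Compound list**
1 | geranyl acetate | CC(C)=CCC/C(C)=C/COC(C)=O | starting material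
2 | (2E,6E)-3,7-dimethyl-8-oxoocta-2,6-dien-1-yl acetate | O=C/C(C)=C/CC/C(C)=C/COC(C)=O | intermediate
3 | (2E,6E)-8-acetoxy-2,6-dimethylocta-2,6-dienoic acid | OC(=O)/C(C)=C/CC/C(C)=C/COC(C)=O | intermediate
4 | (2R,6E)-8-acetoxy-2,6-dimethyloct-6-enoic acid | OC(=O)[C@H](C)CCC/C(C)=C/COC(C)=O | intermediate
5 | tert-butyl (2R,6E)-8-acetoxy-2,6-dimethyloct-6-enoate | CC(C)(C)OC(=O)[C@H](C)CCC/C(C)=C/COC(C)=O | intermediate
6 | tert-butyl (2R,6E)-8-hydroxy-2,6-dimethyloct-6-enoate | CC(C)(C)OC(=O)[C@H](C)CCC/C(C)=C/CO | intermediate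
7 | tert-butyl (2R,6E)-2,6-dimethyl-8-oxooct-6-enoate | CC(C)(C)OC(=O)[C@H](C)CCC/C(C)=C/C=O | intermediate
8 | methyl propiolate | C#CC(=O)OC | starting material
9 | 11-tert-butyl 1-methyl (4R,5E,10R)-4-hydroxy-6,10-dimethylundec-5-en-2-ynedioate | CC(C)(C)OC(=O)[C@H](C)CCC/C(C)=C/[C@@H](O)C#CC(=O)OC | intermediate
10 | tert-butyl (2R)-5-[(2R,3R)-3-[(1S)-1-hydroxy-4-methoxy-4-oxobut-2-yn-1-yl]-2-methyloxiran-2-yl]-2-methylpentanoate | CC(C)(C)OC(=O)[C@H](C)CCC[C@@]1(C)O[C@@H]1[C@@H](O)C#CC(=O)OC | intermediate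
11 | 2-(iodomethyl)-4,4,5,5-tetramethyl-1,3,2-dioxaborolane | CC1(C)OB(CI)OC1(C)C | starting material
12 | bis(diisobutylaluminium) species of 10 after hydroalumination: C6 alkoxide and (E)-α-aluminio enoate, H7 cis to Al | CC(C)(C)OC(=O)[C@H](C)CCC[C@@]1(C)O[C@@H]1[C@@H](O[Al](CC(C)C)CC(C)C)/C=C(/[Al](CC(C)C)CC(C)C)C(=O)OC | intermediate (not isolated)
13 | tert-butyl (2R)-2-methyl-5-[(2R,3R)-2-methyl-3-[(2S)-5-oxo-4-(pinacolborylmethyl)-2,5-dihydrofuran-2-yl]oxiran-2-yl]pentanoate | CC(C)(C)OC(=O)[C@H](C)CCC[C@@]1(C)O[C@@H]1[C@@H]1C=C(CB2OC(C)(C)C(C)(C)O2)C(=O)O1 | intermediate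
14 | tert-butyl (2R,6S,7R)-6,7-dihydroxy-2,6-dimethyl-7-[(2S)-5-oxo-4-(pinacolborylmethyl)-2,5-dihydrofuran-2-yl]heptanoate | CC(C)(C)OC(=O)[C@H](C)CCC[C@](C)(O)[C@H](O)[C@@H]1C=C(CB2OC(C)(C)C(C)(C)O2)C(=O)O1 | intermediate
15 | tert-butyl (2R,6S,7R)-6-hydroxy-2,6-dimethyl-7-(2-methylpropanoyloxy)-7-[(2S)-5-oxo-4-(pinacolborylmethyl)-2,5-dihydrofuran-2-yl]heptanoate | CC(C)(C)OC(=O)[C@H](C)CCC[C@](C)(O)[C@H](OC(=O)C(C)C)[C@@H]1C=C(CB2OC(C)(C)C(C)(C)O2)C(=O)O1 | intermediate
16 | (2R,6S,7R)-6-hydroxy-2,6-dimethyl-7-(2-methylpropanoyloxy)-7-[(2S)-5-oxo-4-(pinacolborylmethyl)-2,5-dihydrofuran-2-yl]heptanoic acid | OC(=O)[C@H](C)CCC[C@](C)(O)[C@H](OC(=O)C(C)C)[C@@H]1C=C(CB2OC(C)(C)C(C)(C)O2)C(=O)O1 | intermediate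
17 | mixed anhydride of 16 with isobutyl hydrogen carbonate | CC(C)COC(=O)OC(=O)[C@H](C)CCC[C@](C)(O)[C@H](OC(=O)C(C)C)[C@@H]1C=C(CB2OC(C)(C)C(C)(C)O2)C(=O)O1 | intermediate (not isolated)
18 | (1R,2S,6R)-8-diazo-2-hydroxy-2,6-dimethyl-7-oxo-1-[(2S)-5-oxo-4-(pinacolborylmethyl)-2,5-dihydrofuran-2-yl]octyl 2-methylpropanoate | [N-]=[N+]=CC(=O)[C@H](C)CCC[C@](C)(O)[C@H](OC(=O)C(C)C)[C@@H]1C=C(CB2OC(C)(C)C(C)(C)O2)C(=O)O1 | intermediate
19 | (1R,2S,6R)-2-hydroxy-2,6-dimethyl-7,8-dioxo-1-[(2S)-5-oxo-4-(pinacolborylmethyl)-2,5-dihydrofuran-2-yl]octyl 2-methylpropanoate (seco keto-aldehyde) | O=CC(=O)[C@H](C)CCC[C@](C)(O)[C@H](OC(=O)C(C)C)[C@@H]1C=C(CB2OC(C)(C)C(C)(C)O2)C(=O)O1 | intermediate (not isolated)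
20 | C8-O-pinacolboryl ether of 21 (primary allylboration adduct) | C=C1C(=O)O[C@H]2[C@H]1[C@@H](OB3OC(C)(C)C(C)(C)O3)C(=O)[C@H](C)CCC[C@](C)(O)[C@@H]2OC(=O)C(C)C | intermediate (not isolated)
21 | (3aR,4R,6R,10S,11R,11aS)-4,10-dihydroxy-6,10-dimethyl-3-methylidene-2,5-dioxododecahydrocyclodeca[b]furan-11-yl 2-methylpropanoate | C=C1C(=O)O[C@H]2[C@H]1[C@@H](O)C(=O)[C@H](C)CCC[C@](C)(O)[C@@H]2OC(=O)C(C)C | intermediate
22 | tiglic acid | C/C=C(\C)C(=O)O | starting material
23 | (2R)-2-methylbutanoic acid | CC[C@@H](C)C(=O)O | intermediate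
24 | (3aS,4R,6R,10S,11R,11aS)-10-hydroxy-6,10-dimethyl-3-methylidene-11-(2-methylpropanoyloxy)-2,5-dioxododecahydrocyclodeca[b]furan-4-yl (2R)-2-methylbutanoate | C=C1C(=O)O[C@H]2[C@H]1[C@@H](OC(=O)[C@H](C)CC)C(=O)[C@H](C)CCC[C@](C)(O)[C@@H]2OC(=O)C(C)C | target

**Step count**
Total: 16 steps. Longest linear sequence: 15 steps (steps 1–14 and 16; step 15 is a one-step side branch).

**Three steps most likely to fail, each with a fallback**

Step 14 (the proposed new macrocyclising allylboration; risks are oligomerisation, hydrate formation of the keto-aldehyde and a mismatched ring fusion). The fallback is the known indium-mediated Barbier macrocyclisation of a bromomethyl butenolide, the kind of allyl-metal ring closure already used for germacranolides. It sets out from 15: oxidation of the C–B bond (H2O2, pH 7 phosphate buffer, THF, 0 °C) gives the 3-(hydroxymethyl)butenolide F5; CBr4/PPh3 in CH2Cl2 gives the 3-(bromomethyl)butenolide F6; CF3CO2H/CH2Cl2 gives the bromo acid F7; iBuOCOCl/N-methylmorpholine gives the mixed carbonic anhydride F8, which with CH2N2 gives the bromo diazoketone F9; dimethyldioxirane gives the bromo keto-aldehyde F10; In powder in THF/H2O at high dilution then closes the ring at C7–C8 and the route is rejoined at 21.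

Step 9 (hydroalumination/borylmethylation next to an epoxide and a free alkoxide; risks are epoxide opening, over-reduction and wrong alkene geometry). The fallback builds the same butenolide by tin and zinc chemistry. It sets out from 10: Bu3SnH with PdCl2(PPh3)2 (2 mol%) in THF adds H and Sn syn across the alkynoate (Sn α to the ester) and the product lactonises to the α-stannyl butenolide F3; I2 in CH2Cl2 at 0 °C gives the α-iodo butenolide F4; Negishi coupling with IZnCH2Bpin (from 11 and Zn) under Pd(PPh3)4 in THF comes back to the route at 13.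

Step 7 (catalyst-controlled alkynylation of a β,β-disubstituted enal; risk is insufficient selectivity at C6, which controls C5 and C4). The fallback sets the carbinol by a metal-free asymmetric reduction. It sets out from 7: addition of lithium methyl propiolate (LiN(SiMe3)2, THF, −78 °C) gives the C6-epimeric propargylic alcohol mixture F1; MnO2 in CH2Cl2 gives the ynone F2; Corey–Bakshi–Shibata reduction ((R)-2-methyl-CBS-oxazaborolidine 10 mol%, catecholborane, toluene, −78 °C, the alkyne acting as the small group) comes back to the route at 9.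

**Further compounds**
F1 | step 7 | 11-tert-butyl 1-methyl (5E,10R)-4-hydroxy-6,10-dimethylundec-5-en-2-ynedioate, both C4 epimers | CC(C)(C)OC(=O)[C@H](C)CCC/C(C)=C/C(O)C#CC(=O)OC
F2 | step 7 | 11-tert-butyl 1-methyl (5E,10R)-6,10-dimethyl-4-oxoundec-5-en-2-ynedioate | CC(C)(C)OC(=O)[C@H](C)CCC/C(C)=C/C(=O)C#CC(=O)OC
F3 | step 9 | tert-butyl (2R)-2-methyl-5-[(2R,3R)-2-methyl-3-[(2S)-5-oxo-4-(tributylstannyl)-2,5-dihydrofuran-2-yl]oxiran-2-yl]pentanoate | CC(C)(C)OC(=O)[C@H](C)CCC[C@@]1(C)O[C@@H]1[C@@H]1C=C([Sn](CCCC)(CCCC)CCCC)C(=O)O1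
F4 | step 9 | tert-butyl (2R)-5-[(2R,3R)-3-[(2S)-4-iodo-5-oxo-2,5-dihydrofuran-2-yl]-2-methyloxiran-2-yl]-2-methylpentanoate | CC(C)(C)OC(=O)[C@H](C)CCC[C@@]1(C)O[C@@H]1[C@@H]1C=C(I)C(=O)O1
F5 | step 14 | tert-butyl (2R,6S,7R)-6-hydroxy-7-[(2S)-4-(hydroxymethyl)-5-oxo-2,5-dihydrofuran-2-yl]-2,6-dimethyl-7-(2-methylpropanoyloxy)heptanoate | CC(C)(C)OC(=O)[C@H](C)CCC[C@](C)(O)[C@H](OC(=O)C(C)C)[C@@H]1C=C(CO)C(=O)O1
F6 | step 14 | tert-butyl (2R,6S,7R)-7-[(2S)-4-(bromomethyl)-5-oxo-2,5-dihydrofuran-2-yl]-6-hydroxy-2,6-dimethyl-7-(2-methylpropanoyloxy)heptanoate | CC(C)(C)OC(=O)[C@H](C)CCC[C@](C)(O)[C@H](OC(=O)C(C)C)[C@@H]1C=C(CBr)C(=O)O1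
F7 | step 14 | (2R,6S,7R)-7-[(2S)-4-(bromomethyl)-5-oxo-2,5-dihydrofuran-2-yl]-6-hydroxy-2,6-dimethyl-7-(2-methylpropanoyloxy)heptanoic acid | OC(=O)[C@H](C)CCC[C@](C)(O)[C@H](OC(=O)C(C)C)[C@@H]1C=C(CBr)C(=O)O1
F8 | step 14 | mixed anhydride of F7 with isobutyl hydrogen carbonate | CC(C)COC(=O)OC(=O)[C@H](C)CCC[C@](C)(O)[C@H](OC(=O)C(C)C)[C@@H]1C=C(CBr)C(=O)O1
F9 | step 14 | (1R,2S,6R)-1-[(2S)-4-(bromomethyl)-5-oxo-2,5-dihydrofuran-2-yl]-8-diazo-2-hydroxy-2,6-dimethyl-7-oxooctyl 2-methylpropanoate | [N-]=[N+]=CC(=O)[C@H](C)CCC[C@](C)(O)[C@H](OC(=O)C(C)C)[C@@H]1C=C(CBr)C(=O)O1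
F10 | step 14 | (1R,2S,6R)-1-[(2S)-4-(bromomethyl)-5-oxo-2,5-dihydrofuran-2-yl]-2-hydroxy-2,6-dimethyl-7,8-dioxooctyl 2-methylpropanoate | O=CC(=O)[C@H](C)CCC[C@](C)(O)[C@H](OC(=O)C(C)C)[C@@H]1C=C(CBr)C(=O)O1
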